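**Strategy.** The five-membered ring C5–C6–C7–C8–C9, with oxygen on C5 and C8 on either side of the gem-dimethyl carbon C9, is the skeleton of 2,2-dimethylcyclopent-4-ene-1,3-dione. The route therefore disconnects C6–C10 and C4–C5 and forms both bonds in one flask. A chiral alkenyl Grignard reagent (C10, C11, C2, C3 and the furan side chain) adds 1,4 under copper–phosphoramidite control, and the resulting C7=C8 enolate masks C8 while vinylmagnesium bromide attacks C5. The precursors are the enedione and a 2-bromo-1,5-diene carrying the C11/C2 pair, built on (S)-4-methyloxolan-2-one. Ring-closing metathesis at C3=C4 then closes the seven-membered ring; C8 reduction, furan oxidation and unmasking of C10 finish the synthesis.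

Key step: step 10

Numbering used below: seven-membered ring C2 (CH–CH3), C3, C4, C5 (C–OH), C6 (CH), C10 (C=O), C11 (quaternary); five-membered ring C5, C6, C7, C8 (CH–OH), C9 (CMe2).
Remark (C8): in the target the hydroxyls on C5 and C8 are cis to each other and to the C6–C10 bond, so hydride must reach C8 from the face opposite the C5 oxygen; reagents that carry the hydride on that oxygen (for example triacetoxyborohydrides) would give the C8 epimer and are not used.
Remark (fragment 2): a lactone template is used for the C11/C2 pair because an acyclic α-methyl-α-alkyl ester enolate has no dependable geometry and an achiral crotyl ester offers no absolute control.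
Assumption: (4S)-4-methyloxolan-2-one (5) is bought as the single enantiomer.
Assumption: the phosphoramidite L [1,1′-binaphthyl-2,2′-diyl N,N-bis(1-phenylethyl)phosphoramidite, the diastereomer with the axis unlike both phenylethyl centres] of the required handedness is taken as the ligand enantiomer matched with the C11 centre of 18; a two-run screen shows which enantiomer this is.
Assumption: metal alkoxides and borates that exist only until the aqueous quench are not numbered, except 20 in step 10.

Step 1
Reactants: 1 3-bromofuran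
Product: 3 2-(furan-3-yl)ethan-1-ol, via furan-3-yllithium 2 (not isolated)
Conditions: n-BuLi, THF, −78 °C; ethylene oxide, BF3·OEt2, −78 °C; H2O
Reagents that add atoms: ethylene oxide, C1CO1
Why: Bromine–lithium exchange at −78 °C gives the 3-lithiofuran before it can isomerise to the 2-lithio species, and BF3-activated ethylene oxide is opened by it at carbon (organolithium epoxide opening).

Step 2
Reactants: 3 2-(furan-3-yl)ethan-1-ol
Product: 4 3-(2-iodoethyl)furan
Conditions: I2, PPh3, imidazole, CH2Cl2, 0 °C → rt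
Reagents that add atoms: iodine, I-I
Why: Appel-type iodination, in which the oxyphosphonium salt of the primary alcohol is displaced by iodide in an SN2 reaction under conditions that leave the furan alone.

Step 3
Reactants: 5 (4S)-4-methyloxolan-2-one
Product: 7 (3S,4S)-3,4-dimethyloxolan-2-one, via lithium enolate 6 (not isolated)
Conditions: LiN(i-Pr)2, THF, −78 °C; MeI, −78 → −40 °C
Reagents that add atoms: iodomethane, C-I
Why: Kinetic enolate alkylation of a butyrolactone, in which MeI enters anti to the C4 methyl group to give the trans lactone; the new C3 centre is flattened again in step 4, so its ratio is not critical.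

Step 4
Reactants: 7 (3S,4S)-3,4-dimethyloxolan-2-one; 4 3-(2-iodoethyl)furan
Product: 9 (3S,4S)-3-[2-(furan-3-yl)ethyl]-3,4-dimethyloxolan-2-one, via lithium enolate 8 (not isolated)
Conditions: LiN(i-Pr)2, THF, −78 °C; 4, DMPU, −78 → −20 °C
Reagents that add atoms: none
Why: Second lactone enolate alkylation, in which the planar C3 enolate 8 is attacked by the primary iodide on the face away from the C4 methyl group (1,2-induction in a five-membered ring), so the furylethyl chain ends trans and the C3 methyl cis to the C4 methyl, which is the C11/C2 relationship of the target; the order of the two alkylations decides the quaternary configuration.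

Step 5
Reactants: 9 (3S,4S)-3-[2-(furan-3-yl)ethyl]-3,4-dimethyloxolan-2-one
Product: 10 (3S,4S)-3-[2-(furan-3-yl)ethyl]-5-hydroxy-3,4-dimethylpentan-2-one (in equilibrium with its cyclic hemiketal)
Conditions: MeLi (1.1 equiv), Et2O, −78 °C; H2O at −78 °C
Reagents that add atoms: methyllithium, [Li]C
Why: Single addition of MeLi to a lactone, in which the lithium lactolate survives at −78 °C and opens to the methyl ketone only on quench, so no tertiary alcohol forms and the α-quaternary centre cannot epimerise.

Step 6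
Reactants: 10 (3S,4S)-3-[2-(furan-3-yl)ethyl]-5-hydroxy-3,4-dimethylpentan-2-one
Product: 11 (2S,3S)-3-[2-(furan-3-yl)ethyl]-2,3-dimethyl-4-oxopentanal
Conditions: Dess–Martin periodinane, CH2Cl2, 0 °C → rt
Reagents that add atoms: none
Why: Dess–Martin oxidation of the primary alcohol of the open-chain tautomer under non-basic conditions should give the aldehyde without epimerising the adjacent C–H centre or triggering aldol closure onto the methyl ketone.

Step 7
Reactants: 11 (2S,3S)-3-[2-(furan-3-yl)ethyl]-2,3-dimethyl-4-oxopentanal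
Product: 12 (3S,4R)-3-[2-(furan-3-yl)ethyl]-3,4-dimethylhex-5-en-2-one
Conditions: Ph3PCH3Br, KN(SiMe3)2, THF, 0 °C; then 11, −78 → 0 °C
Reagents that add atoms: methyltriphenylphosphonium bromide, C[P+](c1ccccc1)(c1ccccc1)c1ccccc1.[Br-]
Why: Wittig methylenation, in which the unstabilised ylide adds to the aldehyde at low temperature far faster than to the ketone shielded by the quaternary carbon and faster than it deprotonates the α-centre.

Step 8
Reactants: 12 (3S,4R)-3-[2-(furan-3-yl)ethyl]-3,4-dimethylhex-5-en-2-one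
Product: 13 (3S,4R)-2-bromo-3-[2-(furan-3-yl)ethyl]-3,4-dimethylhexa-1,5-diene (fragment 2)
Conditions: (PhO)3P (1.3 equiv), Br2 (1.2 equiv), CH2Cl2, −60 °C; then Et3N, 12, −60 → 40 °C
Reagents that add atoms: bromine, BrBr
Why: Ketone-to-alkenyl bromide conversion with the triphenyl phosphite–bromine reagent, in which the bromophosphonium species activates the carbonyl oxygen and Et3N removes a proton from the only enolisable side, the methyl group, so the 2-bromo-1-alkene is the sole regioisomer; premixing the phosphite in excess leaves no free Br2 for the furan or the vinyl group.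

Step 9
Reactants: 14 2,2-dimethylcyclopentane-1,3-dione
Product: 16 2,2-dimethylcyclopent-4-ene-1,3-dione, via bromo dione 15 (not isolated)
Conditions: CuBr2 (2.2 equiv), MeOH, reflux
Reagents that add atoms: none
Why: Bromination–dehydrobromination, in which CuBr2 brominates the enolisable α-position and the bromo dione 15 loses HBr in the hot methanol to give the cross-conjugated enedione, the gem-dimethyl carbon blocking any further enolisation.

Step 10
Reactants: 13 (3S,4R)-2-bromo-3-[2-(furan-3-yl)ethyl]-3,4-dimethylhexa-1,5-diene; 16 2,2-dimethylcyclopent-4-ene-1,3-dione; 17 vinylmagnesium bromide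
Product: 21 (3S,4R)-3-ethenyl-4-[(3S,4R)-3-[2-(furan-3-yl)ethyl]-3,4-dimethylhexa-1,5-dien-2-yl]-3-hydroxy-2,2-dimethylcyclopentan-1-one, via alkenylmagnesium bromide 18 (not isolated), via magnesium enolate 19 (not isolated), via magnesium alkoxide enolate 20 (not isolated)
Conditions: Mg, 2-MeTHF, 45 °C; then 16, CuBr·SMe2 (5 mol %), L (10 mol %, the enantiomer that gives (3R)-19), CH2Cl2, −78 °C, slow addition of 18; then 17 (3 equiv), −78 → −30 °C; pH 7 buffer
Reagents that add atoms: none
Why: Magnesium insertion turns 13 into Grignard reagent 18, which transmetalates to the chiral copper–phosphoramidite complex and adds its alkenyl group 1,4 to one of the two enantiotopic faces at either alkene carbon of 16 (π-complexation, C–C bond formation at C6, release of the bromomagnesium enolate 19 spanning C7–C8). Because C8 now rests as an enolate, vinylmagnesium bromide can attack only the C5 ketone, giving 20, and neutral quench returns the C8 ketone in 21; the closest known reaction type is the copper-catalysed desymmetrising conjugate addition of organometallic reagents to 2,2-disubstituted cyclopent-4-ene-1,3-diones followed by 1,2-addition to the unmasked carbonyl. No ring is closed. C6 is set by the ligand (reagent control, chosen so that the C11 centre next to the nucleophilic carbon reinforces it) and C5 by the new C6 substituent, which makes the vinyl group enter anti so that C5–OH ends cis to the C10 branch. The step needs 1,4- over 1,2-addition of 18 (copper catalysis, slow addition at −78 °C, a nucleophile hindered by its neighbouring quaternary carbon), no proton transfer between C6–H and the enolate (low temperature, magnesium counter-ion) and C5/C8 differentiation, which the enolate itself supplies. Keeping the enolate until the quench also blocks retro-aldol cleavage of the C5 alkoxide.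

Step 11
Reactants: 21 (3S,4R)-3-ethenyl-4-[(3S,4R)-3-[2-(furan-3-yl)ethyl]-3,4-dimethylhexa-1,5-dien-2-yl]-3-hydroxy-2,2-dimethylcyclopentan-1-one
Product: 22 (1S,3R,5R)-1-ethenyl-5-[(3S,4R)-3-[2-(furan-3-yl)ethyl]-3,4-dimethylhexa-1,5-dien-2-yl]-2,2-dimethylcyclopentane-1,3-diol
Conditions: NaBH4, CeCl3·7H2O, MeOH, −78 → −40 °C
Reagents that add atoms: none
Why: Luche-type reduction with external hydride, in which the pseudo-axial C5–OH and the C6 side chain lie on one face of the cyclopentanone, so borohydride should enter C8 from the opposite face and give the 8R alcohol cis to C5–OH (steric approach control); the methoxyborohydrides formed in methanol do not exchange onto the tertiary C5–OH, so no hydride is delivered from that oxygen.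

Step 12
Reactants: 22 (1S,3R,5R)-1-ethenyl-5-[(3S,4R)-3-[2-(furan-3-yl)ethyl]-3,4-dimethylhexa-1,5-dien-2-yl]-2,2-dimethylcyclopentane-1,3-diol
Product: 23 (2R,3aR,5S,6R,8aS)-5-[2-(furan-3-yl)ethyl]-1,1,5,6-tetramethyl-4-methylidene-2,3,3a,4,5,6-hexahydroazulene-2,8a(1H)-diol
Conditions: second-generation Grubbs catalyst (5 mol %), CH2Cl2 (5 mM), 40 °C
Reagents that add atoms: none
Why: Ring-closing metathesis of the two monosubstituted vinyl groups forms the seven-membered ring with loss of ethene, the fully substituted C5 and C11 favouring closure, whereas the C10 methylene could only close four-membered rings and stays out.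

Step 13
Reactants: 23 (2R,3aR,5S,6R,8aS)-5-[2-(furan-3-yl)ethyl]-1,1,5,6-tetramethyl-4-methylidene-2,3,3a,4,5,6-hexahydroazulene-2,8a(1H)-diol
Product: 24 (2R,3aR,5S,6R,8aS)-5-[2-(furan-3-yl)ethyl]-1,1,5,6-tetramethyl-4-methylideneoctahydroazulene-2,8a(1H)-diol
Conditions: H2 (1 atm), RhCl(PPh3)3 (10 mol %), benzene/EtOH, rt
Reagents that add atoms: none
Why: Homogeneous hydrogenation with RhCl(PPh3)3 discriminates by steric access, so the cis-disubstituted ring alkene is reduced while the 1,1-disubstituted methylene wedged between C11 and C6 and the aromatic furan are not.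

Step 14
Reactants: 24 (2R,3aR,5S,6R,8aS)-5-[2-(furan-3-yl)ethyl]-1,1,5,6-tetramethyl-4-methylideneoctahydroazulene-2,8a(1H)-diol
Product: 26 4-{2-[(2R,3aR,5S,6R,8aS)-2,8a-dihydroxy-1,1,5,6-tetramethyl-4-methylidenedecahydroazulen-5-yl]ethyl}-5-hydroxyfuran-2(5H)-one (both lactol epimers), via furan endoperoxide 25 (not isolated)
Conditions: O2, hν, rose bengal, i-Pr2NEt, CH2Cl2, −78 °C
Reagents that add atoms: dioxygen (as singlet oxygen), O=O
Why: Photooxygenation of a 3-alkylfuran, in which [4+2] addition of singlet oxygen gives endoperoxide 25 and the hindered amine removes the proton at the furan carbon remote from the side chain (Kornblum–DeLaMare type fragmentation), placing the carbonyl there and the hydroxyl next to the side chain; the hindered 1,1-disubstituted alkene is a poor ene partner at −78 °C.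

Step 15
Reactants: 26 4-{2-[(2R,3aR,5S,6R,8aS)-2,8a-dihydroxy-1,1,5,6-tetramethyl-4-methylidenedecahydroazulen-5-yl]ethyl}-5-hydroxyfuran-2(5H)-one
Product: 28 4-{2-[(2R,3aR,5S,6R,8aS)-2,8a-dihydroxy-1,1,5,6-tetramethyl-4-methylidenedecahydroazulen-5-yl]ethyl}furan-2(5H)-one, via sodium hydroxy enoate 27 (not isolated)
Conditions: NaBH4, EtOH, 0 °C; then 1 M HCl to pH 3
Reagents that add atoms: none
Why: Borohydride reduction of the ring-opened formyl form of the hydroxybutenolide gives the (Z)-hydroxy enoate 27, which lactonises on acidification to the 4-substituted furan-2(5H)-one; no ketone is present at this stage to compete.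

Step 16
Reactants: 28 4-{2-[(2R,3aR,5S,6R,8aS)-2,8a-dihydroxy-1,1,5,6-tetramethyl-4-methylidenedecahydroazulen-5-yl]ethyl}furan-2(5H)-one
Product: 30 (2R,3aS,5S,6R,8aS)-2,8a-dihydroxy-1,1,5,6-tetramethyl-5-[2-(5-oxo-2,5-dihydrofuran-3-yl)ethyl]octahydroazulen-4(1H)-one (CNP0077405.1), via ozonide 29 (not isolated)
Conditions: O3 (1 equiv, Sudan red 7B end point), CH2Cl2, −78 °C; then PPh3, −78 °C → rt
Reagents that add atoms: ozone, [O-][O+]=O
Why: Ozonolysis, in which ozone adds to the electron-rich 1,1-disubstituted alkene much faster than to the electron-poor butenolide alkene, and PPh3 reduces the ozonide 29 to the C10 ketone under neutral conditions that should not epimerise C6 or dehydrate the C5 carbinol.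

**Compound list**

1 | 3-bromofuran | Brc1ccoc1 | starting material
2 | furan-3-yllithium | [Li]c1ccoc1 | intermediate (not isolated)
3 | 2-(furan-3-yl)ethan-1-ol | OCCc1ccoc1 | intermediate
4 | 3-(2-iodoethyl)furan | ICCc1ccoc1 | intermediate
5 | (4S)-4-methyloxolan-2-one | O=C1C[C@H](C)CO1 | starting material
6 | lithium (4S)-4-methyl-4,5-dihydrofuran-2-olate | [Li]OC1=C[C@H](C)CO1 | intermediate (not isolated)
7 | (3S,4S)-3,4-dimethyloxolan-2-one (trans) | O=C1[C@@H](C)[C@H](C)CO1 | intermediate
8 | lithium (4S)-3,4-dimethyl-4,5-dihydrofuran-2-olate | [Li]OC1=C(C)[C@H](C)CO1 | intermediate (not isolated)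
9 | (3S,4S)-3-[2-(furan-3-yl)ethyl]-3,4-dimethyloxolan-2-one (chain trans to the C4 methyl) | O=C1[C@@](C)(CCc2ccoc2)[C@H](C)CO1 | intermediate
10 | (3S,4S)-3-[2-(furan-3-yl)ethyl]-5-hydroxy-3,4-dimethylpentan-2-one | CC(=O)[C@@](C)(CCc1ccoc1)[C@H](C)CO | intermediate
11 | (2S,3S)-3-[2-(furan-3-yl)ethyl]-2,3-dimethyl-4-oxopentanal | CC(=O)[C@@](C)(CCc1ccoc1)[C@H](C)C=O | intermediate
12 | (3S,4R)-3-[2-(furan-3-yl)ethyl]-3,4-dimethylhex-5-en-2-one | CC(=O)[C@@](C)(CCc1ccoc1)[C@H](C)C=C | intermediate
13 | (3S,4R)-2-bromo-3-[2-(furan-3-yl)ethyl]-3,4-dimethylhexa-1,5-diene (fragment 2) | BrC(=C)[C@@](C)(CCc1ccoc1)[C@H](C)C=C | intermediate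
14 | 2,2-dimethylcyclopentane-1,3-dione | CC1(C)C(=O)CCC1=O | starting material
15 | 4-bromo-2,2-dimethylcyclopentane-1,3-dione (racemic) | CC1(C)C(=O)CC(Br)C1=O | intermediate (not isolated)
16 | 2,2-dimethylcyclopent-4-ene-1,3-dione | O=C1C=CC(=O)C1(C)C | intermediate
17 | vinylmagnesium bromide | C=C[Mg]Br | starting material
18 | [(3S,4R)-3-[2-(furan-3-yl)ethyl]-3,4-dimethylhexa-1,5-dien-2-yl]magnesium bromide | Br[Mg]C(=C)[C@@](C)(CCc1ccoc1)[C@H](C)C=C | intermediate (not isolated)
19 | bromomagnesium (3R)-3-[(3S,4R)-3-[2-(furan-3-yl)ethyl]-3,4-dimethylhexa-1,5-dien-2-yl]-5,5-dimethyl-4-oxocyclopent-1-en-1-olate (enolate across C7–C8) | Br[Mg]OC1=C[C@H](C(=C)[C@@](C)(CCc2ccoc2)[C@H](C)C=C)C(=O)C1(C)C | intermediate (not isolated)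
20 | bis(bromomagnesium) (3R,4S)-4-ethenyl-3-[(3S,4R)-3-[2-(furan-3-yl)ethyl]-3,4-dimethylhexa-1,5-dien-2-yl]-5,5-dimethylcyclopent-1-ene-1,4-bis(olate) | Br[Mg]OC1=C[C@H](C(=C)[C@@](C)(CCc2ccoc2)[C@H](C)C=C)[C@@](O[Mg]Br)(C=C)C1(C)C | intermediate (not isolated)
21 | (3S,4R)-3-ethenyl-4-[(3S,4R)-3-[2-(furan-3-yl)ethyl]-3,4-dimethylhexa-1,5-dien-2-yl]-3-hydroxy-2,2-dimethylcyclopentan-1-one (C5–OH cis to the C6 branch) | C=C[C@]1(O)[C@H](CC(=O)C1(C)C)C(=C)[C@@](C)(CCc1ccoc1)[C@H](C)C=C | intermediate
22 | (1S,3R,5R)-1-ethenyl-5-[(3S,4R)-3-[2-(furan-3-yl)ethyl]-3,4-dimethylhexa-1,5-dien-2-yl]-2,2-dimethylcyclopentane-1,3-diol (cis 1,3-diol) | C=C[C@]1(O)[C@H](C[C@@H](O)C1(C)C)C(=C)[C@@](C)(CCc1ccoc1)[C@H](C)C=C | intermediate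
23 | (2R,3aR,5S,6R,8aS)-5-[2-(furan-3-yl)ethyl]-1,1,5,6-tetramethyl-4-methylidene-2,3,3a,4,5,6-hexahydroazulene-2,8a(1H)-diol (trans-fused, C3=C4 alkene) | C[C@@H]1C=C[C@]2(O)[C@H](C[C@@H](O)C2(C)C)C(=C)[C@@]1(C)CCc1ccoc1 | intermediate
24 | (2R,3aR,5S,6R,8aS)-5-[2-(furan-3-yl)ethyl]-1,1,5,6-tetramethyl-4-methylideneoctahydroazulene-2,8a(1H)-diol | C[C@@H]1CC[C@]2(O)[C@H](C[C@@H](O)C2(C)C)C(=C)[C@@]1(C)CCc1ccoc1 | intermediate
25 | 2,3,7-trioxabicyclo[2.2.1]hept-5-ene (furan endoperoxide) of 24 | C[C@@H]1CC[C@]2(O)[C@H](C[C@@H](O)C2(C)C)C(=C)[C@@]1(C)CCC1=CC2OOC1O2 | intermediate (not isolated)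
26 | 4-{2-[(2R,3aR,5S,6R,8aS)-2,8a-dihydroxy-1,1,5,6-tetramethyl-4-methylidenedecahydroazulen-5-yl]ethyl}-5-hydroxyfuran-2(5H)-one (lactol epimers) | C[C@@H]1CC[C@]2(O)[C@H](C[C@@H](O)C2(C)C)C(=C)[C@@]1(C)CCC1=CC(=O)OC1O | intermediate
27 | sodium (2Z)-4-hydroxy-3-{2-[(2R,3aR,5S,6R,8aS)-2,8a-dihydroxy-1,1,5,6-tetramethyl-4-methylidenedecahydroazulen-5-yl]ethyl}but-2-enoate | C[C@@H]1CC[C@]2(O)[C@H](C[C@@H](O)C2(C)C)C(=C)[C@@]1(C)CC/C(CO)=C/C(=O)[O-].[Na+] | intermediate (not isolated)
28 | 4-{2-[(2R,3aR,5S,6R,8aS)-2,8a-dihydroxy-1,1,5,6-tetramethyl-4-methylidenedecahydroazulen-5-yl]ethyl}furan-2(5H)-one | C[C@@H]1CC[C@]2(O)[C@H](C[C@@H](O)C2(C)C)C(=C)[C@@]1(C)CCC1=CC(=O)OC1 | intermediate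
29 | spiro-1,2,4-trioxolane (secondary ozonide) of 28 at C10, both spiro epimers | C[C@@H]1CC[C@]2(O)[C@H](C[C@@H](O)C2(C)C)C3(OOCO3)[C@@]1(C)CCC1=CC(=O)OC1 | intermediate (not isolated)
30 | (2R,3aS,5S,6R,8aS)-2,8a-dihydroxy-1,1,5,6-tetramethyl-5-[2-(5-oxo-2,5-dihydrofuran-3-yl)ethyl]octahydroazulen-4(1H)-one | C[C@@H]1CC[C@]2(O)[C@H](C[C@@H](O)C2(C)C)C(=O)[C@@]1(C)CCC1=CC(=O)OC1 | target

**Step count**

Total: 16 steps (fragment 2: 8; enedione: 1; fragment union: 1; endgame: 6).
Longest linear sequence: 14 steps from 3-bromofuran (steps 1, 2, 4–8, 10–16).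

**Steps most likely to fail**

Step 10. What may go wrong:
- uncatalysed 1,2-addition of 18 to a dione carbonyl;
- incomplete discrimination of the two enantiotopic faces at either alkene carbon if ligand and C11 centre are mismatched;
- proton transfer from C6–H to the enolate or to vinylmagnesium bromide, so that the C5 ketone is enolised and not attacked.

Fallback: it sets out from 13 and 16 and comes back at 21. The conjugate addition alone is run with Me3SiCl in the flask, so that the enolate is captured as the trimethylsilyl enol ether F1, which is isolated and, if ligand control is incomplete, freed from its C6 epimer by chromatography. The C5 ketone of F1 is then treated with the organocerium reagent made from 17 and CeCl3, which suppresses enolisation of the hindered ketone, to give the silyl enol ether carbinol F2. Aqueous citric acid in THF hydrolyses the enol ether of F2 to 21.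

Step 8. What may go wrong:
- transfer of electrophilic bromine from the halophosphonium reagent to the furan or the terminal alkene;
- stalling of carbonyl activation because the ketone sits next to a quaternary carbon.

Fallback: it sets out from 12 and comes back at 21. Hydrazine hydrate and Et3N in ethanol convert 12 into the hydrazone F3. Barton iodination of F3 (I2, tetramethylguanidine, THF) gives the alkenyl iodide F4. Iodine–magnesium exchange on F4 with i-PrMgCl·LiCl at −20 °C gives the alkenylmagnesium chloride F5, which takes the place of 18 under the conditions of step 10.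

Step 11. What may go wrong:
- hydride entering C8 on the face of the C5 oxygen, either through a transient alkoxyborohydride or because the two faces differ less than expected, which gives the 1,3-trans diol.

Fallback: it sets out from 21 and comes back at 22. N-(Trimethylsilyl)imidazole converts the C5 hydroxyl into the trimethylsilyl ether ketone F6, which can neither carry hydride nor leave its face open. LiBH(s-Bu)3 at −78 °C then reduces C8 from the opposite face to the silyl ether alcohol F7, and Bu4NF removes the silyl group to give 22.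

**Further compounds**

F1 | step 10 | (5R)-5-[(3S,4R)-3-[2-(furan-3-yl)ethyl]-3,4-dimethylhexa-1,5-dien-2-yl]-2,2-dimethyl-3-[(trimethylsilyl)oxy]cyclopent-3-en-1-one | C[Si](C)(C)OC1=C[C@H](C(=C)[C@@](C)(CCc2ccoc2)[C@H](C)C=C)C(=O)C1(C)C
F2 | step 10 | (1S,5R)-1-ethenyl-5-[(3S,4R)-3-[2-(furan-3-yl)ethyl]-3,4-dimethylhexa-1,5-dien-2-yl]-2,2-dimethyl-3-[(trimethylsilyl)oxy]cyclopent-3-en-1-ol | C[Si](C)(C)OC1=C[C@H](C(=C)[C@@](C)(CCc2ccoc2)[C@H](C)C=C)[C@@](O)(C=C)C1(C)C
F3 | step 8 | (3S,4R)-3-[2-(furan-3-yl)ethyl]-3,4-dimethylhex-5-en-2-one hydrazone | NN=C(C)[C@@](C)(CCc1ccoc1)[C@H](C)C=C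
F4 | step 8 | (3S,4R)-3-[2-(furan-3-yl)ethyl]-2-iodo-3,4-dimethylhexa-1,5-diene | IC(=C)[C@@](C)(CCc1ccoc1)[C@H](C)C=C
F5 | step 8 | [(3S,4R)-3-[2-(furan-3-yl)ethyl]-3,4-dimethylhexa-1,5-dien-2-yl]magnesium chloride (LiCl complex) | Cl[Mg]C(=C)[C@@](C)(CCc1ccoc1)[C@H](C)C=C
F6 | step 11 | (3S,4R)-3-ethenyl-4-[(3S,4R)-3-[2-(furan-3-yl)ethyl]-3,4-dimethylhexa-1,5-dien-2-yl]-2,2-dimethyl-3-[(trimethylsilyl)oxy]cyclopentan-1-one | C=C[C@]1(O[Si](C)(C)C)[C@H](CC(=O)C1(C)C)C(=C)[C@@](C)(CCc1ccoc1)[C@H](C)C=C
F7 | step 11 | (1R,3S,4R)-3-ethenyl-4-[(3S,4R)-3-[2-(furan-3-yl)ethyl]-3,4-dimethylhexa-1,5-dien-2-yl]-2,2-dimethyl-3-[(trimethylsilyl)oxy]cyclopentan-1-ol | C=C[C@]1(O[Si](C)(C)C)[C@H](C[C@@H](O)C1(C)C)C(=C)[C@@](C)(CCc1ccoc1)[C@H](C)C=C
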